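**Retrosynthetic overview**
1. The target comes from 22 by one acid unmasking (tert-butyl ester, dimethyl acetal). The Z-alkene comes from a Z-selective cross metathesis of the C-10 dec-9-enoate with oct-7-en-1-ol.
2. The 10S carbinol comes from exo-face 1,2-reduction of the C-10 enone. The 2S formyl centre is set by base equilibration.
3. Ring C is closed last, by ring-closing metathesis between an angular allylic alcohol on C-1 and an acrylate on C-7.
4. Rings A and B are closed together: a thiyl-radical-catalysed [3+2] isomerisation of a spiro vinylcyclopropane lactone onto its own homoprenyl alkene.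
5. The vinylcyclopropane comes from an α-methylene lactone and an allylic sulfonium ylide. The lactone comes from a catalytic asymmetric conjugate addition to furan-2(5H)-one. Ring order: sacrificial lactone, then A and B, then C.

Assumption: cedrane numbering is used from compound 11 on (C-1 quaternary, C-2 formyl-bearing, C-5 fusion CH, C-6 CMe2, C-7 bridgehead CH, C-8 carboxyl-bearing, C-10 oxygenated, C-11 bridge CH2, C-12 formyl carbon), and the 2S formyl epimer of the target (CHO anti to C-10) is taken to be the thermodynamically preferred one.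

**Step 1**
Reactants: 1 5-bromo-2-methylpent-2-ene; 2 furan-2(5H)-one
Product: 5 (4R)-4-(4-methylpent-3-en-1-yl)oxolan-2-one, via homoprenylmagnesium bromide 3 (not isolated), via bis(homoprenyl)zinc 4 (not isolated)
Conditions: 1, Mg, THF; ZnCl2 (0.5 equiv), then 1,4-dioxane, filter; 2, (CuOTf)2·C6H6 (2.5 mol %), valine-derived phosphine–peptide ligand (5 mol %), PhMe, −30 °C; aq NH4Cl
Reagents that add atoms: none
Why: This is a copper-catalysed enantioselective conjugate addition of a dialkylzinc to an unsaturated lactone, in which the chiral monovalent copper complex selects one butenolide face and sets the R centre (later C-2), the only stereocentre in the route that needs a chiral catalyst.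

**Step 2**
Reactants: 5 (4R)-4-(4-methylpent-3-en-1-yl)oxolan-2-one
Product: 7 (4R)-3-methylidene-4-(4-methylpent-3-en-1-yl)oxolan-2-one, via sodium formyl-lactone enolate 6 (not isolated)
Conditions: NaH, HCO2Et, Et2O, 0 °C to rt; then (CH2O)n, THF, reflux
Reagents that add atoms: paraformaldehyde (as formaldehyde) C=O
Why: In this formylation and deformylative α-methylenation of a lactone, the formyl enolate adds to formaldehyde and loses formate, giving the exocyclic CH2 (later C-11) without touching the stereocentre.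

**Step 3**
Reactants: 7 (4R)-3-methylidene-4-(4-methylpent-3-en-1-yl)oxolan-2-one; 8 tert-butyl 2-(bromomethyl)prop-2-enoate
Product: 10 spiro vinylcyclopropane lactone (7R; cyclopropane isomers), via allylic thiolanium bromide 9 (not isolated)
Conditions: 8, tetrahydrothiophene, MeCN, rt; then 7, Cs2CO3, MeCN, 0 °C to rt
Reagents that add atoms: none
Why: In this sulfonium-ylide cyclopropanation (Michael-initiated ring closure), the allylic ylide adds through its α-carbon to the exocyclic CH2 and the lactone enolate displaces tetrahydrothiophene, and the two new cyclopropane stereocentres need no control because step 4 erases both.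

**Step 4**
Reactants: 10 spiro vinylcyclopropane lactone
Product: 11 tricyclic lactone acrylate (1S,2R,5S,7R)
Conditions: PhSSPh (0.3 equiv), AIBN (0.1 equiv), PhH (0.01 M), reflux, sunlamp
Reagents that add atoms: none
Why: In this thiyl-radical-catalysed intramolecular vinylcyclopropane–alkene [3+2] annulation, PhS• adds to the acrylate CH2, the cyclopropylcarbinyl radical opens to the lactone-stabilised tertiary C-1 radical, a 5-exo attack on the electron-rich prenyl alkene closes ring A (chair transition state with the lactone CH2O pseudo-equatorial, so C-6 ends trans to C-12 and cis to C-11), and the nucleophilic C-6 radical closes ring B by 5-exo addition to the allyl sulfide enoate (C-10 pseudo-equatorial, so the C-7 side chain ends cis to C-10) before loss of PhS• restores the acrylate.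

**Step 5**
Reactants: 11 tricyclic lactone acrylate
Product: 13 diol diene (1S,2R,5S,7R; C-10 epimers), via lactol 12 (not isolated)
Conditions: i-Bu2AlH (1.1 equiv), CH2Cl2, −78 °C; then CH2=CHMgBr (4 equiv), THF, −78 to 0 °C; Rochelle salt
Reagents that add atoms: vinylmagnesium bromide C=C[Mg]Br
Why: The lactone is partly reduced and the Grignard reagent then adds to the ring-opened hydroxy aldehyde, the hindered tert-butyl ester survives at low temperature, and the C-10 epimer ratio does not matter because C-10 is oxidised in step 7.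

**Step 6**
Reactants: 13 diol diene
Product: 14 cedrene diol (1S,2R,5S,7R; C-10 epimers)
Conditions: second-generation Hoveyda–Grubbs catalyst (5 mol %), PhMe (0.005 M), 80 °C
Reagents that add atoms: none
Why: Ring-closing metathesis of the allylic alcohol vinyl group with the 1,1-disubstituted acrylate closes ring C because both groups sit cis-1,3 on ring B, and it delivers the C-8 ester, the C-8/C-9 alkene and the C-10 oxygen in their final positions.

**Step 7**
Reactants: 14 cedrene diol
Product: 16 keto aldehyde (1S,2S,5S,7R), via 2-epi keto aldehyde 15 (not isolated)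
Conditions: Dess–Martin periodinane (3 equiv), CH2Cl2, rt; aq Na2S2O3/NaHCO3 wash; then DBU (0.2 equiv), CH2Cl2, rt
Reagents that add atoms: none
Why: A double Dess–Martin oxidation is followed by base epimerisation through the C-2 enolate, which moves the formyl group off the face where it nearly eclipses the C-10 carbonyl and onto the face of the small C-11 CH2, setting 2S under thermodynamic control.

**Step 8**
Reactants: 16 keto aldehyde
Product: 18 hydroxy acetal (1S,2S,5S,7R,10S), via enone dimethyl acetal 17 (not isolated)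
Conditions: HC(OMe)3, CeCl3·7H2O, MeOH, rt; then NaBH4, −78 °C
Reagents that add atoms: trimethyl orthoformate COC(OC)OC
Why: In this Luche–Gemal sequence the cerium salt acetalises only the aldehyde and the Luche 1,2-reduction then takes the enone, with hydride arriving on the exo face (the C-11 bridge side) because H-5 and the endo C-6 methyl close the endo face, which gives the endo 10S alcohol.

**Step 9**
Reactants: 18 hydroxy acetal; 19 dec-9-enoic acid
Product: 20 C-10 dec-9-enoate
Conditions: DCC, DMAP, CH2Cl2, rt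
Reagents that add atoms: none
Why: This Steglich esterification meets only one free hydroxyl group, C-10 keeps its configuration because the C–O bond is not broken, and the acetal shields C-2 from DMAP.

**Step 10**
Reactants: 20 C-10 dec-9-enoate; 21 oct-7-en-1-ol
Product: 22 protected target with the (9Z)-16-hydroxyhexadec-9-enoate chain
Conditions: 21 (5 equiv), Grubbs Z-selective catalyst (N-adamantyl-chelated, N-2,6-diisopropylphenyl NHC ruthenium nitrate 2-isopropoxybenzylidene, 3 mol %), THF, 35 °C, static vacuum
Reagents that add atoms: none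
Why: In this Z-selective cross metathesis of two terminal alkenes the chelated catalyst forces a syn metallacycle and so gives the Z-alkene, tolerates the free alcohol, and leaves the trisubstituted conjugated ring alkene alone.

**Step 11**
Reactants: 22 protected target
Product: 23 target CNP0214056.2
Conditions: TFA/CH2Cl2/H2O (4:8:1), 0 °C to rt; aq NaHCO3, then pH 3
Reagents that add atoms: water O
Why: Acidolysis removes the tert-butyl ester and hydrolyses the dimethyl acetal in one flask, the electron-poor allylic C-10 ester does not ionise, and any acid enolisation at C-2 returns the favoured 2S aldehyde.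

**Compound list**
1 | 5-bromo-2-methylpent-2-ene | CC(C)=CCCBr | starting material
2 | furan-2(5H)-one | O=C1C=CCO1 | starting material
3 | (4-methylpent-3-en-1-yl)magnesium bromide | CC(C)=CCC[Mg]Br | intermediate
4 | bis(4-methylpent-3-en-1-yl)zinc | CC(C)=CCC[Zn]CCC=C(C)C | intermediate
5 | (4R)-4-(4-methylpent-3-en-1-yl)oxolan-2-one | O=C1C[C@@H](CCC=C(C)C)CO1 | intermediate
6 | sodium [(4R)-4-(4-methylpent-3-en-1-yl)-2-oxooxolan-3-ylidene]methanolate | O=C1OC[C@H](CCC=C(C)C)C1=C[O-].[Na+] | intermediate
7 | (4R)-3-methylidene-4-(4-methylpent-3-en-1-yl)oxolan-2-one | O=C1OC[C@H](CCC=C(C)C)C1=C | intermediate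
8 | tert-butyl 2-(bromomethyl)prop-2-enoate | C=C(CBr)C(=O)OC(C)(C)C | starting material
9 | 1-[2-(tert-butoxycarbonyl)prop-2-en-1-yl]thiolan-1-ium bromide | C=C(C[S+]1CCCC1)C(=O)OC(C)(C)C.[Br-] | intermediate
10 | tert-butyl 2-[(7R)-7-(4-methylpent-3-en-1-yl)-4-oxo-5-oxaspiro[2.4]heptan-1-yl]prop-2-enoate (isomers at the two cyclopropane centres) | O=C1OC[C@H](CCC=C(C)C)C12CC2C(=C)C(=O)OC(C)(C)C | intermediate
11 | tricyclic lactone acrylate: cis-bicyclo[3.3.0]octane (rings A and B, 6,6-dimethyl), γ-lactone C10(=O)–O–C12H2 cis-fused on C1–C2, 1-(tert-butoxycarbonyl)ethenyl on C7 cis to C10; (1S,2R,5S,7R) | CC1(C)[C@H](C(=C)C(=O)OC(C)(C)C)C[C@@]2(C(=O)OC3)[C@H]3CC[C@@H]12 | intermediate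
12 | lactol of 11 (C10 hemiacetal, anomers) | CC1(C)[C@H](C(=C)C(=O)OC(C)(C)C)C[C@@]2(C(O)OC3)[C@H]3CC[C@@H]12 | intermediate
13 | diol diene: C1 carries CH(OH)CH=CH2 (C10 epimers), C2 carries CH2OH cis to it, C7 carries the tert-butyl acrylate; (1S,2R,5S,7R) | CC1(C)[C@H](C(=C)C(=O)OC(C)(C)C)C[C@@]2(C(O)C=C)[C@H](CO)CC[C@@H]12 | intermediate
14 | tert-butyl (1S,2R,5S,7R)-10-hydroxy-2-(hydroxymethyl)-6,6-dimethyltricyclo[5.3.1.0(1,5)]undec-8-ene-8-carboxylate (C10 epimers) | CC1(C)[C@H]2C[C@@]3(C(O)C=C2C(=O)OC(C)(C)C)[C@H](CO)CC[C@@H]13 | intermediate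
15 | tert-butyl (1S,2R,5S,7R)-2-formyl-6,6-dimethyl-10-oxotricyclo[5.3.1.0(1,5)]undec-8-ene-8-carboxylate | CC1(C)[C@H]2C[C@@]3(C(=O)C=C2C(=O)OC(C)(C)C)[C@H](C=O)CC[C@@H]13 | intermediate
16 | tert-butyl (1S,2S,5S,7R)-2-formyl-6,6-dimethyl-10-oxotricyclo[5.3.1.0(1,5)]undec-8-ene-8-carboxylate | CC1(C)[C@H]2C[C@@]3(C(=O)C=C2C(=O)OC(C)(C)C)[C@@H](C=O)CC[C@@H]13 | intermediate
17 | tert-butyl (1S,2S,5S,7R)-2-(dimethoxymethyl)-6,6-dimethyl-10-oxotricyclo[5.3.1.0(1,5)]undec-8-ene-8-carboxylate | CC1(C)[C@H]2C[C@@]3(C(=O)C=C2C(=O)OC(C)(C)C)[C@@H](C(OC)OC)CC[C@@H]13 | intermediate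
18 | tert-butyl (1S,2S,5S,7R,10S)-2-(dimethoxymethyl)-10-hydroxy-6,6-dimethyltricyclo[5.3.1.0(1,5)]undec-8-ene-8-carboxylate | CC1(C)[C@H]2C[C@@]3([C@@H](O)C=C2C(=O)OC(C)(C)C)[C@@H](C(OC)OC)CC[C@@H]13 | intermediate
19 | dec-9-enoic acid | C=CCCCCCCCC(=O)O | starting material
20 | tert-butyl (1S,2S,5S,7R,10S)-10-(dec-9-enoyloxy)-2-(dimethoxymethyl)-6,6-dimethyltricyclo[5.3.1.0(1,5)]undec-8-ene-8-carboxylate | CC1(C)[C@H]2C[C@@]3([C@@H](OC(=O)CCCCCCCC=C)C=C2C(=O)OC(C)(C)C)[C@@H](C(OC)OC)CC[C@@H]13 | intermediate
21 | oct-7-en-1-ol | C=CCCCCCCO | starting material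
22 | tert-butyl (1S,2S,5S,7R,10S)-2-(dimethoxymethyl)-10-{[(9Z)-16-hydroxyhexadec-9-enoyl]oxy}-6,6-dimethyltricyclo[5.3.1.0(1,5)]undec-8-ene-8-carboxylate | CC1(C)[C@H]2C[C@@]3([C@@H](OC(=O)CCCCCCC/C=C\CCCCCCO)C=C2C(=O)OC(C)(C)C)[C@@H](C(OC)OC)CC[C@@H]13 | intermediate
23 | (1S,2S,5S,7R,10S)-2-formyl-10-{[(9Z)-16-hydroxyhexadec-9-enoyl]oxy}-6,6-dimethyltricyclo[5.3.1.0(1,5)]undec-8-ene-8-carboxylic acid | CC1(C)[C@H]2C[C@@]3([C@@H](OC(=O)CCCCCCC/C=C\CCCCCCO)C=C2C(=O)O)[C@@H](C=O)CC[C@@H]13 | target

**Total step count:** 11. **Longest linear sequence:** 11 (from 1 and 2 to 23).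

**Steps most likely to fail**

**Step 4 (radical bicyclisation).**
- Risks: the catalytic chain may stall, or the tertiary C-6 radical may be trapped by the disulfide.
- Fallback, from 10 back to 11:
  - Add PhSH (1 M, AIBN, 80 °C) across 10. Fast hydrogen transfer then intercepts the opened radical and gives the ring-opened allyl sulfide lactone F1.
  - Selenenylate the lactone enolate of F1 (LDA, PhSeCl, −78 °C) to the α-phenylselanyl lactone F2.
  - Run the two ring closures as a stoichiometric tin hydride chain (Bu3SnH by syringe pump, AIBN, PhH, reflux). The C-1 radical now forms irreversibly from the C–Se bond, and the chain ends with loss of PhS• to give 11.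

**Step 3 (ylide cyclopropanation).**
- Risk: the allylic sulfonium salt is itself an electrophile and may consume its own ylide.
- Fallback, from 7 (with 8) back to 10:
  - Turn 8 into tert-butyl 2-[(phenylsulfonyl)methyl]prop-2-enoate F3 with PhSO2Na in DMF.
  - Add the potassium anion of F3 (KOt-Bu, THF, −40 °C) to 7. Conjugate addition and 1,3-elimination of sulfinate follow, which is the sulfone cyclopropanation used for chrysanthemates, and this closes the same vinylcyclopropane 10.

**Step 10 (Z-selective cross metathesis).**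
- Risks: homodimers and incomplete Z selectivity on late material.
- Fallback, from 20 back to 22:
  - Cleave only the terminal alkene of 20 (OsO4 cat., NaIO4, 2,6-lutidine, dioxane/water). The conjugated ring alkene is too electron-poor to compete, and the product is the 9-oxononanoate ester F4.
  - Make (7-hydroxyheptyl)triphenylphosphonium bromide F5 from 7-bromoheptan-1-ol and PPh3.
  - Join F4 and F5 in a salt-free Z-selective Wittig reaction (NaHMDS 2 equiv, THF, −78 °C) to give 22.

**Further compounds**
F1 | step 4 | tert-butyl 4-[(4R)-4-(4-methylpent-3-en-1-yl)-2-oxooxolan-3-yl]-2-[(phenylsulfanyl)methyl]but-2-enoate | O=C1OC[C@H](CCC=C(C)C)C1CC=C(CSc1ccccc1)C(=O)OC(C)(C)C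
F2 | step 4 | tert-butyl 4-[(4S)-4-(4-methylpent-3-en-1-yl)-2-oxo-3-(phenylselanyl)oxolan-3-yl]-2-[(phenylsulfanyl)methyl]but-2-enoate | O=C1OC[C@H](CCC=C(C)C)C1([Se]c1ccccc1)CC=C(CSc1ccccc1)C(=O)OC(C)(C)C
F3 | step 3 | tert-butyl 2-[(phenylsulfonyl)methyl]prop-2-enoate | C=C(CS(=O)(=O)c1ccccc1)C(=O)OC(C)(C)C
F4 | step 10 | tert-butyl (1S,2S,5S,7R,10S)-2-(dimethoxymethyl)-6,6-dimethyl-10-[(9-oxononanoyl)oxy]tricyclo[5.3.1.0(1,5)]undec-8-ene-8-carboxylate | CC1(C)[C@H]2C[C@@]3([C@@H](OC(=O)CCCCCCCC=O)C=C2C(=O)OC(C)(C)C)[C@@H](C(OC)OC)CC[C@@H]13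
F5 | step 10 | (7-hydroxyheptyl)triphenylphosphonium bromide | OCCCCCCC[P+](c1ccccc1)(c1ccccc1)c1ccccc1.[Br-]
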